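**Plan**

Numbering of each identical half: C1 (ester C=O), C2(Me)=C3, C4=C5, C6, C7, C8(Me), C9 (carbinol CH), C10 (CH2). The oxazole atoms are O1', C2', N3', C4', C5', and C10 sits on C5'.
Cuts: first both C1–O–C9 ester bonds of the C2-symmetric 20-membered diolide, which leaves one hydroxy acid. Then C4=C5, then C4'–C5' and O1'–C2' of the oxazole, then C9–C10 and O–C5' of a four-membered lactone.
Enabling feature: the C9 oxygen and O1' stand 1,3 to each other across C10, so the array O–C9–C10–C5'(O1') is an oxetan-2-one ring (O, C9, C10, C5'). Its carbonyl carbon and oxygen become C5' and O1' of the oxazole ring, and its ring oxygen stays on C9.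
Forward order: alkylation at C8, ketene–aldehyde [2+2] (oxetanone ring), opening with lithiomethyl isocyanide (oxazole ring), extension at C5 to a phosphonium salt, Wittig joining with a C1–C4 butenolide, cyclodimerisation (20-membered ring).
Stereochemistry: C8 (R) comes from the benzyloxazolidinone auxiliary and C9 (R) from the cinchona catalyst, with the C9–O bond never broken afterwards. 2Z comes from the butenolide ring and 4Z from the lithium-free Wittig reaction.

Key step: step 6

Assumption: O-trimethylsilylquinine is taken to give the (4R)-lactone, by analogy with quinine-catalysed ketene–aldehyde cycloadditions; if the opposite sense is found, the pseudoenantiomeric O-trimethylsilylquinidine replaces it with no other change.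

**Step 1**
Reactants: 1 (S)-4-benzyl-3-propionyloxazolidin-2-one; 2 allyl iodide
Product: 4 (S)-4-benzyl-3-[(R)-2-methylpent-4-enoyl]oxazolidin-2-one, via sodium enolate 3 (not isolated)
Conditions: NaN(SiMe3)2 (1.1 equiv), THF, −78 °C; then 2 (3 equiv), −78 → −45 °C
Reagents that add atoms: none
Why: Evans asymmetric alkylation: the chelated sodium (Z)-enolate 3 has one face covered by the benzyl group of the auxiliary, so allyl iodide should enter from the open face and set C8 as R.

**Step 2**
Reactants: 4 (S)-4-benzyl-3-[(R)-2-methylpent-4-enoyl]oxazolidin-2-one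
Product: 5 (R)-2-methylpent-4-en-1-ol
Conditions: LiBH4, H2O (1 equiv), Et2O, 0 °C
Reagents that add atoms: none
Why: Hydride reduction of the N-acyl oxazolidinone (reductive auxiliary removal) takes place at the more electrophilic exocyclic carbonyl, leaves the alkene and the C8 centre alone and returns the auxiliary.

**Step 3**
Reactants: 5 (R)-2-methylpent-4-en-1-ol
Product: 6 (R)-2-methylpent-4-enal
Conditions: Dess–Martin periodinane, CH2Cl2, 0 °C → rt; short silica plug, careful concentration, used at once
Reagents that add atoms: none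
Why: Dess–Martin oxidation runs without base near neutrality, so the primary alcohol should stop at the aldehyde and the enolisable C8 centre should hold, provided that the volatile product is used at once.

**Step 4**
Reactants: 6 (R)-2-methylpent-4-enal; 7 acetyl chloride
Product: 9 (4R)-4-[(2R)-pent-4-en-2-yl]oxetan-2-one, via ketene 8 (not isolated)
Conditions: O-trimethylsilylquinine (10 mol%), LiClO4 (1 equiv), iPr2NEt (2.5 equiv), CH2Cl2/Et2O, −78 → −40 °C, 7 added over several hours by syringe pump
Reagents that add atoms: none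
Why: Alkaloid and Lewis acid co-catalysed acyl halide–aldehyde cyclocondensation (a Wynberg-type ketene–aldehyde [2+2]): ketene 8 is taken up by the quinuclidine nitrogen as an ammonium enolate, which adds to the lithium-bound aldehyde in a closed transition state and lactonises, so that the catalyst sets C9 as R while the Felkin–Anh bias of the α-methyl aldehyde (8,9-syn) points the same way.

**Step 5**
Reactants: 10 N-methylformamide
Product: 11 methyl isocyanide
Conditions: TsCl, quinoline, 75 °C, reduced pressure, product distilled into a −78 °C trap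
Reagents that add atoms: none
Why: Dehydration of an N-alkylformamide with a sulfonyl chloride and an amine base is the standard isocyanide synthesis, and continuous distillation of the low-boiling product out of the high-boiling medium drives it.

**Step 6**
Reactants: 9 (4R)-4-[(2R)-pent-4-en-2-yl]oxetan-2-one; 11 methyl isocyanide
Product: 14 (2R,3R)-3-methyl-1-(oxazol-5-yl)hex-5-en-2-ol, via lithiomethyl isocyanide 12 (not isolated), via dilithio isocyano enolate 13 (not isolated)
Conditions: 11 (2.5 equiv), n-BuLi (2.4 equiv), THF, −78 °C; then 9 added slowly, −78 → 0 °C; AcOH, 0 °C → rt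
Reagents that add atoms: none
Why: Lithiomethyl isocyanide 12 adds to the lactone carbonyl C5' (forming C4'–C5'), and the tetrahedral intermediate collapses with acyl–oxygen cleavage because this releases the strain of the oxetanone ring, so the C9 alkoxide is set free with the C9–O bond untouched. A second equivalent of 12 deprotonates the acidic α-isocyano ketone to the (Z)-enolate 13, which stands in equilibrium with the 2-lithiooxazole and is drawn fully to the aromatic ring when acetic acid protonates C2'. The closest known reaction type is the Schöllkopf oxazole synthesis, the acylation of α-metallated isocyanides by esters and lactones, taken together with the acyl-selective opening of β-lactones by hard lithium carbanions such as phosphonate anions and ester enolates. The oxazole closes in a 5-endo-dig mode by attack of the enolate oxygen O1' on the isocyanide carbon C2'. No stereocentre is created, and C8 and C9 are carried over unchanged from 9. The step needs acyl rather than alkyl C–O cleavage and addition rather than deprotonation at C10, which the hard lithium nucleophile, the low temperature, the slow addition of 9 to an excess of 12, the strained and therefore highly electrophilic carbonyl and the steric shielding of the branched secondary C9 should secure, while immediate enolate formation guards against a second addition and against retro-aldol cleavage.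

**Step 7**
Reactants: 14 (2R,3R)-3-methyl-1-(oxazol-5-yl)hex-5-en-2-ol
Product: 15 5-[(2R,3R)-2-(tert-butyldimethylsilyloxy)-3-methylhex-5-en-1-yl]oxazole
Conditions: TBSOTf, 2,6-lutidine, CH2Cl2, 0 °C
Reagents that add atoms: tert-butyldimethylsilyl triflate, CC(C)(C)[Si](C)(C)OS(=O)(=O)C(F)(F)F
Why: Silyl ether formation with a silyl triflate and a hindered pyridine base is the usual way to protect a branched secondary alcohol, and the weakly basic oxazole nitrogen is silylated only reversibly.

**Step 8**
Reactants: 15 5-[(2R,3R)-2-(tert-butyldimethylsilyloxy)-3-methylhex-5-en-1-yl]oxazole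
Product: 17 (4R,5R)-5-(tert-butyldimethylsilyloxy)-4-methyl-6-(oxazol-5-yl)hexan-1-ol, via B-alkyl-9-BBN adduct 16 (not isolated)
Conditions: 9-BBN, THF, 0 °C → rt; then NaOH (3 M aq.), H2O2 (30%), 0 °C
Reagents that add atoms: hydrogen peroxide, OO
Why: Brown hydroboration–oxidation: the bulky dialkylborane adds to the monosubstituted alkene with boron on the terminal carbon C5, and alkaline peroxide replaces boron by hydroxyl without harm to silyl ether or oxazole.

**Step 9**
Reactants: 17 (4R,5R)-5-(tert-butyldimethylsilyloxy)-4-methyl-6-(oxazol-5-yl)hexan-1-ol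
Product: 18 5-[(2R,3R)-2-(tert-butyldimethylsilyloxy)-6-iodo-3-methylhexyl]oxazole
Conditions: I2, PPh3, imidazole, CH2Cl2, 0 °C
Reagents that add atoms: iodine, II
Why: Appel-type iodination (PPh3, I2, imidazole) turns the primary alcohol into the iodide by SN2 displacement of the oxyphosphonium group under nearly neutral conditions.

**Step 10**
Reactants: 18 5-[(2R,3R)-2-(tert-butyldimethylsilyloxy)-6-iodo-3-methylhexyl]oxazole
Product: 19 [(4R,5R)-5-(tert-butyldimethylsilyloxy)-4-methyl-6-(oxazol-5-yl)hexyl]triphenylphosphonium iodide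
Conditions: PPh3 (3 equiv), iPr2NEt (0.2 equiv), MeCN, 80 °C
Reagents that add atoms: triphenylphosphine, c1ccc(cc1)P(c1ccccc1)c1ccccc1
Why: Quaternisation of PPh3 by a primary alkyl iodide (SN2) is the standard entry to Wittig salts, and phosphorus is far more nucleophilic than the oxazole nitrogen.

**Step 11**
Reactants: 20 3-methyl-2-furoic acid
Product: 22 5-hydroxy-3-methylfuran-2(5H)-one (racemic lactol), via furan endoperoxide 21 (not isolated)
Conditions: O2, 5,10,15,20-tetraphenylporphyrin (0.5 mol%), visible light, CH2Cl2, 0 °C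
Reagents that add atoms: dioxygen, O=O
Why: Dye-sensitised photooxygenation: singlet oxygen adds [4+2] across C2 and C5 of the furan and endoperoxide 21 fragments with loss of CO2, which leaves the lactone carbonyl next to the methyl-bearing carbon and locks the future C2=C3 bond as Z inside the five-membered ring.

**Step 12**
Reactants: 19 [(4R,5R)-5-(tert-butyldimethylsilyloxy)-4-methyl-6-(oxazol-5-yl)hexyl]triphenylphosphonium iodide; 22 5-hydroxy-3-methylfuran-2(5H)-one
Product: 25 (2Z,4Z,8R,9R)-9-(tert-butyldimethylsilyloxy)-2,8-dimethyl-10-(oxazol-5-yl)deca-2,4-dienoic acid, via phosphorus ylide 23 (not isolated), via sodium aldehydo carboxylate 24 (not isolated)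
Conditions: 19, NaN(SiMe3)2 (1.0 equiv), THF, −78 → 0 °C; separately 22 (1.5 equiv), NaN(SiMe3)2 (1.5 equiv), THF/DMPU, −78 °C; solutions combined at −78 °C → rt; then HCl (1 M aq.) to pH 4
Reagents that add atoms: none
Why: Wittig olefination of a non-stabilised ylide under lithium-free conditions proceeds through the kinetically favoured cis-oxaphosphetane and should give the 4Z alkene, while base opens the lactol 22 to the aldehydo carboxylate 24 whose 2Z geometry is inherited from the ring.

**Step 13**
Reactants: 25 (2Z,4Z,8R,9R)-9-(tert-butyldimethylsilyloxy)-2,8-dimethyl-10-(oxazol-5-yl)deca-2,4-dienoic acid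
Product: 26 (2Z,4Z,8R,9R)-9-hydroxy-2,8-dimethyl-10-(oxazol-5-yl)deca-2,4-dienoic acid
Conditions: HF·pyridine, pyridine, THF, 0 °C → rt
Reagents that add atoms: none
Why: Fluoride-induced cleavage of the silyl ether with buffered HF·pyridine is driven by the strong Si–F bond and is mild enough for the acid-sensitive and base-sensitive (2Z,4Z)-dienoic acid.

**Step 14**
Reactants: 26 (2Z,4Z,8R,9R)-9-hydroxy-2,8-dimethyl-10-(oxazol-5-yl)deca-2,4-dienoic acid (two molecules)
Product: 29 (3Z,5Z,9R,10R,13Z,15Z,19R,20R)-3,9,13,19-tetramethyl-10,20-bis(oxazol-5-ylmethyl)-1,11-dioxacycloicosa-3,5,13,15-tetraene-2,12-dione, via monomer mixed anhydride 27 (not isolated), via linear dimer mixed anhydride 28 (not isolated)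
Conditions: 2,4,6-trichlorobenzoyl chloride, Et3N, THF, rt; then DMAP, toluene (about 0.02 M), rt
Reagents that add atoms: none
Why: Yamaguchi esterification and macrolactonisation in one flask: at moderate concentration the C9 hydroxyl of one activated monomer 27 should be acylated intermolecularly faster than it closes the strained ten-membered ring, and the resulting 28 then closes the less strained twenty-membered ring, with retention at C9 because only acyl–oxygen bonds are formed.

**Compound list**

1 | (S)-4-benzyl-3-propionyloxazolidin-2-one | CCC(=O)N1[C@@H](Cc2ccccc2)COC1=O | starting material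
2 | allyl iodide | C=CCI | starting material
3 | sodium (Z)-enolate of 1 | C/C=C(\[O-])N1[C@@H](Cc2ccccc2)COC1=O.[Na+] | intermediate
4 | (S)-4-benzyl-3-[(R)-2-methylpent-4-enoyl]oxazolidin-2-one | C=CC[C@@H](C)C(=O)N1[C@@H](Cc2ccccc2)COC1=O | intermediate
5 | (R)-2-methylpent-4-en-1-ol | C=CC[C@@H](C)CO | intermediate
6 | (R)-2-methylpent-4-enal | C=CC[C@@H](C)C=O | intermediate
7 | acetyl chloride | CC(=O)Cl | starting material
8 | ketene | C=C=O | intermediate
9 | (4R)-4-[(2R)-pent-4-en-2-yl]oxetan-2-one | C=CC[C@@H](C)[C@@H]1OC(=O)C1 | intermediate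
10 | N-methylformamide | CNC=O | starting material
11 | methyl isocyanide | C[N+]#[C-] | intermediate
12 | lithiomethyl isocyanide | [Li]C[N+]#[C-] | intermediate
13 | dilithium alkoxide (Z)-enolate of (4R,5R)-4-hydroxy-1-isocyano-5-methyloct-7-en-2-one | C=CC[C@@H](C)[C@@H](C/C([O-])=C/[N+]#[C-])[O-].[Li+].[Li+] | intermediate
14 | (2R,3R)-3-methyl-1-(oxazol-5-yl)hex-5-en-2-ol | C=CC[C@@H](C)[C@@H](Cc1cnco1)O | intermediate
15 | 5-[(2R,3R)-2-(tert-butyldimethylsilyloxy)-3-methylhex-5-en-1-yl]oxazole | C=CC[C@@H](C)[C@@H](Cc1cnco1)O[Si](C)(C)C(C)(C)C | intermediate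
16 | 9-[(4R,5R)-5-(tert-butyldimethylsilyloxy)-4-methyl-6-(oxazol-5-yl)hexyl]-9-borabicyclo[3.3.1]nonane | C1CC2CCCC(C1)B2CCC[C@@H](C)[C@@H](Cc1cnco1)O[Si](C)(C)C(C)(C)C | intermediate
17 | (4R,5R)-5-(tert-butyldimethylsilyloxy)-4-methyl-6-(oxazol-5-yl)hexan-1-ol | OCCC[C@@H](C)[C@@H](Cc1cnco1)O[Si](C)(C)C(C)(C)C | intermediate
18 | 5-[(2R,3R)-2-(tert-butyldimethylsilyloxy)-6-iodo-3-methylhexyl]oxazole | ICCC[C@@H](C)[C@@H](Cc1cnco1)O[Si](C)(C)C(C)(C)C | intermediate
19 | [(4R,5R)-5-(tert-butyldimethylsilyloxy)-4-methyl-6-(oxazol-5-yl)hexyl]triphenylphosphonium iodide | [I-].c1ccccc1[P+](c1ccccc1)(c1ccccc1)CCC[C@@H](C)[C@@H](Cc1cnco1)O[Si](C)(C)C(C)(C)C | intermediate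
20 | 3-methyl-2-furoic acid | Cc1ccoc1C(=O)O | starting material
21 | 6-methyl-2,3,7-trioxabicyclo[2.2.1]hept-5-ene-1-carboxylic acid (racemic) | OC(=O)C12OOC(O1)C=C2C | intermediate
22 | 5-hydroxy-3-methylfuran-2(5H)-one (racemic lactol) | CC1=CC(O)OC1=O | intermediate
23 | [(4R,5R)-5-(tert-butyldimethylsilyloxy)-4-methyl-6-(oxazol-5-yl)hexylidene]triphenylphosphorane | c1ccccc1P(c1ccccc1)(c1ccccc1)=CCC[C@@H](C)[C@@H](Cc1cnco1)O[Si](C)(C)C(C)(C)C | intermediate
24 | sodium (Z)-2-methyl-4-oxobut-2-enoate | [Na+].[O-]C(=O)/C(C)=C\C=O | intermediate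
25 | (2Z,4Z,8R,9R)-9-(tert-butyldimethylsilyloxy)-2,8-dimethyl-10-(oxazol-5-yl)deca-2,4-dienoic acid | OC(=O)/C(C)=C\C=C/CC[C@@H](C)[C@@H](Cc1cnco1)O[Si](C)(C)C(C)(C)C | intermediate
26 | (2Z,4Z,8R,9R)-9-hydroxy-2,8-dimethyl-10-(oxazol-5-yl)deca-2,4-dienoic acid | OC(=O)/C(C)=C\C=C/CC[C@@H](C)[C@@H](Cc1cnco1)O | intermediate
27 | mixed anhydride of 26 and 2,4,6-trichlorobenzoic acid | Clc1cc(Cl)cc(Cl)c1C(=O)OC(=O)/C(C)=C\C=C/CC[C@@H](C)[C@@H](Cc1cnco1)O | intermediate
28 | linear dimer (O9 of one unit acylated by C1 of the other), free C9 hydroxyl at one end, 2,4,6-trichlorobenzoic mixed anhydride at the other | Clc1cc(Cl)cc(Cl)c1C(=O)OC(=O)/C(C)=C\C=C/CC[C@@H](C)[C@@H](Cc1cnco1)OC(=O)/C(C)=C\C=C/CC[C@@H](C)[C@@H](Cc1cnco1)O | intermediate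
29 | (3Z,5Z,9R,10R,13Z,15Z,19R,20R)-3,9,13,19-tetramethyl-10,20-bis(oxazol-5-ylmethyl)-1,11-dioxacycloicosa-3,5,13,15-tetraene-2,12-dione (CNP0414419.1) | C/C1=C/C=C\CC[C@@H](C)[C@@H](Cc2cnco2)OC(=O)/C(C)=C\C=C/CC[C@@H](C)[C@@H](Cc2cnco2)OC1=O | target

**Counts**

Total step count: 14.
Longest linear sequence: 12 steps (1, 2, 3, 4, 6, 7, 8, 9, 10, 12, 13, 14, starting from 1).

**Steps most likely to fail**

**Step 6.**
- What may go wrong: the basic carbanion may remove a C10 proton instead of adding to the carbonyl. It may attack C9 with alkyl–oxygen cleavage. The C9–C10 bond may break by retro-aldol cleavage before the second deprotonation has taken place.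
- Fallback: the oxazole is built by a van Leusen synthesis on an aldehyde, which needs no strong carbanion. It sets out from 9.
- The lactone is opened at the acyl carbon with MeNH(OMe)·HCl and Me2AlCl in CH2Cl2 to give (3R,4R)-3-hydroxy-N-methoxy-N,4-dimethylhept-6-enamide F1.
- Silylation (TBSOTf, 2,6-lutidine) gives (3R,4R)-3-(tert-butyldimethylsilyloxy)-N-methoxy-N,4-dimethylhept-6-enamide F2.
- Reduction with iBu2AlH in THF at −78 °C gives (3R,4R)-3-(tert-butyldimethylsilyloxy)-4-methylhept-6-enal F3.
- Tosylmethyl isocyanide with K2CO3 in MeOH then turns the aldehyde carbon into C5' and the aldehyde oxygen into O1'. The route is rejoined at 15.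

**Step 14.**
- What may go wrong: a single activated hydroxy acid may close to the ten-membered monolactone. Open-chain oligomers may grow. The activated dienoyl unit may drift from Z to E by reversible conjugate addition of DMAP.
- Fallback: the two ester bonds are made one after the other with differentiated chain ends, so ring size is fixed by construction. It sets out from 25.
- One portion is esterified under Mitsunobu conditions (2-(trimethylsilyl)ethanol, PPh3, diisopropyl azodicarboxylate). These conditions activate the alcohol and not the dienoic acid. The product is 2-(trimethylsilyl)ethyl (2Z,4Z,8R,9R)-9-(tert-butyldimethylsilyloxy)-2,8-dimethyl-10-(oxazol-5-yl)deca-2,4-dienoate F4.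
- HF·pyridine removes only the silyl ether and gives 2-(trimethylsilyl)ethyl (2Z,4Z,8R,9R)-9-hydroxy-2,8-dimethyl-10-(oxazol-5-yl)deca-2,4-dienoate F5.
- A Yamaguchi esterification with a second portion of 25 gives the doubly protected linear dimer F6.
- Bu4NF in THF cleaves both silicon groups and gives (2Z,4Z,8R,9R)-9-{[(2Z,4Z,8R,9R)-9-hydroxy-2,8-dimethyl-10-(oxazol-5-yl)deca-2,4-dienoyl]oxy}-2,8-dimethyl-10-(oxazol-5-yl)deca-2,4-dienoic acid F7.
- This seco acid is closed at high dilution by a Shiina macrolactonisation (2-methyl-6-nitrobenzoic anhydride, DMAP, CH2Cl2). The route is rejoined at 29.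

**Step 12.**
- What may go wrong: the anionic aldehyde may be poorly soluble and slow to react, which would leave time for proton transfer from oxazole C2'–H to the ylide. The 4Z selectivity may erode. The 2Z bond may drift to E.
- Fallback: the acid is carried through the olefination as a neutral, soluble ester and is released afterwards without acid or base. It sets out from 22 and 19.
- Alkylation of 22 with allyl bromide and K2CO3 in DMF traps the open carboxylate form and gives allyl (Z)-2-methyl-4-oxobut-2-enoate F8.
- The ylide 23, made from 19 with NaN(SiMe3)2 as before, is treated with this aldehyde in THF at −78 °C. It should give allyl (2Z,4Z,8R,9R)-9-(tert-butyldimethylsilyloxy)-2,8-dimethyl-10-(oxazol-5-yl)deca-2,4-dienoate F9.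
- Deallylation under zerovalent palladium catalysis (Pd(PPh3)4, morpholine, THF, rt) frees the acid. The route is rejoined at 25.

**Further compounds**

F1 | step 6 | (3R,4R)-3-hydroxy-N-methoxy-N,4-dimethylhept-6-enamide | C=CC[C@@H](C)[C@@H](CC(=O)N(C)OC)O
F2 | step 6 | (3R,4R)-3-(tert-butyldimethylsilyloxy)-N-methoxy-N,4-dimethylhept-6-enamide | C=CC[C@@H](C)[C@@H](CC(=O)N(C)OC)O[Si](C)(C)C(C)(C)C
F3 | step 6 | (3R,4R)-3-(tert-butyldimethylsilyloxy)-4-methylhept-6-enal | C=CC[C@@H](C)[C@@H](CC=O)O[Si](C)(C)C(C)(C)C
F4 | step 14 | 2-(trimethylsilyl)ethyl (2Z,4Z,8R,9R)-9-(tert-butyldimethylsilyloxy)-2,8-dimethyl-10-(oxazol-5-yl)deca-2,4-dienoate | C[Si](C)(C)CCOC(=O)/C(C)=C\C=C/CC[C@@H](C)[C@@H](Cc1cnco1)O[Si](C)(C)C(C)(C)C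
F5 | step 14 | 2-(trimethylsilyl)ethyl (2Z,4Z,8R,9R)-9-hydroxy-2,8-dimethyl-10-(oxazol-5-yl)deca-2,4-dienoate | C[Si](C)(C)CCOC(=O)/C(C)=C\C=C/CC[C@@H](C)[C@@H](Cc1cnco1)O
F6 | step 14 | doubly protected linear dimer (F5 acylated at O9 by 25) | C[Si](C)(C)CCOC(=O)/C(C)=C\C=C/CC[C@@H](C)[C@@H](Cc1cnco1)OC(=O)/C(C)=C\C=C/CC[C@@H](C)[C@@H](Cc1cnco1)O[Si](C)(C)C(C)(C)C
F7 | step 14 | (2Z,4Z,8R,9R)-9-{[(2Z,4Z,8R,9R)-9-hydroxy-2,8-dimethyl-10-(oxazol-5-yl)deca-2,4-dienoyl]oxy}-2,8-dimethyl-10-(oxazol-5-yl)deca-2,4-dienoic acid | OC(=O)/C(C)=C\C=C/CC[C@@H](C)[C@@H](Cc1cnco1)OC(=O)/C(C)=C\C=C/CC[C@@H](C)[C@@H](Cc1cnco1)O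
F8 | step 12 | allyl (Z)-2-methyl-4-oxobut-2-enoate | C=CCOC(=O)/C(C)=C\C=O
F9 | step 12 | allyl (2Z,4Z,8R,9R)-9-(tert-butyldimethylsilyloxy)-2,8-dimethyl-10-(oxazol-5-yl)deca-2,4-dienoate | C=CCOC(=O)/C(C)=C\C=C/CC[C@@H](C)[C@@H](Cc1cnco1)O[Si](C)(C)C(C)(C)C
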